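Ring C is opened at C2–C3. C2 is at once benzylic to ring B and α to the ring oxygen O1. In an open precursor it is therefore merely the CH2 of a 4-oxybenzyl aryl ether, the most hydridic C–H site present. C3, α to the C4 ketone, can be a carbenoid carbon. A chiral dirhodium carboxylate decomposes the achiral diazomethyl ketone 8. 1,6-Insertion into one of the two enantiotopic O–CH2 hydrogens then forms C2–C3, closes ring C and sets the only stereocentre (2S) in one operation. The hexasubstituted ring A, prenyl included, is completed beforehand from a commercial acetophenone. A single BCl3 step finally frees both phenols.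

Key step: step 5

Numbering: flavanone numbering is used (O1, C2, C3, C4 = ketone, C4a, C5–C8, C8a; primed numbers for ring B).
Assumption 1: 1 (sold as 6-hydroxy-2,3,4-trimethoxyacetophenone), 3 and 5 are catalogue compounds.
Assumption 2: the enantiomer of Rh2(PTTL)4, dirhodium tetrakis[N-phthaloyl-tert-leucinate], that selects the pro-S hydrogen is chosen by trial.

Step 1
Reactants: 1 1-(6-hydroxy-2,3,4-trimethoxyphenyl)ethan-1-one
Product: 2 1-(2-hydroxy-3-iodo-4,5,6-trimethoxyphenyl)ethan-1-one
Conditions: NIS, TFA (cat.), MeCN, 0 °C to rt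
Reagents that add atoms: N-iodosuccinimide O=C1CCC(=O)N1I
Why: Electrophilic aromatic iodination; the only free ring position (the future C8) is activated by the ortho hydroxyl, the ortho methoxy and the para methoxy group, so a single iodide should form.

Step 2
Reactants: 2 1-(2-hydroxy-3-iodo-4,5,6-trimethoxyphenyl)ethan-1-one; 3 4-(benzyloxy)benzyl chloride
Product: 4 1-(2-{[4-(benzyloxy)phenyl]methoxy}-3-iodo-4,5,6-trimethoxyphenyl)ethan-1-one
Conditions: K2CO3, Bu4NI (cat.), DMF, 60 °C
Reagents that add atoms: none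
Why: Williamson ether synthesis; the phenoxide of 2 displaces chloride from the reactive benzylic chloride 3 (SN2), which installs the future C2 as an O-bound CH2 together with the masked ring B.

Step 3
Reactants: 4 1-(2-{[4-(benzyloxy)phenyl]methoxy}-3-iodo-4,5,6-trimethoxyphenyl)ethan-1-one; 5 tributyl(3-methylbut-2-en-1-yl)stannane
Product: 6 1-[2-{[4-(benzyloxy)phenyl]methoxy}-4,5,6-trimethoxy-3-(3-methylbut-2-en-1-yl)phenyl]ethan-1-one
Conditions: Pd(PPh3)4 (cat.), DMF, 100 °C, degassed
Reagents that add atoms: none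
Why: Stille coupling; oxidative addition of zerovalent palladium into the aryl iodide, allyl transfer from tin and reductive elimination at the less hindered allyl terminus should give the linear prenyl arene under neutral conditions that leave the ketone and both benzyl ethers alone.

Step 4
Reactants: 6 1-[2-{[4-(benzyloxy)phenyl]methoxy}-4,5,6-trimethoxy-3-(3-methylbut-2-en-1-yl)phenyl]ethan-1-one
Product: 8 1-[2-{[4-(benzyloxy)phenyl]methoxy}-4,5,6-trimethoxy-3-(3-methylbut-2-en-1-yl)phenyl]-2-diazoethan-1-one, via α-trifluoroacetyl ketone 7 (not isolated)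
Conditions: LiHMDS, THF, −78 °C, then CF3CO2CH2CF3; dilute HCl wash; then MsN3, Et3N, H2O (1 equiv), MeCN, rt
Reagents that add atoms: methanesulfonyl azide CS(=O)(=O)N=[N+]=[N-]; 2,2,2-trifluoroethyl trifluoroacetate O=C(OCC(F)(F)F)C(F)(F)F (its CF3CO group is kept only in 7)
Why: Detrifluoroacetylative diazo transfer (Regitz-type); the lithium enolate of the methyl ketone is C-acylated to the activated 1,3-diketone 7, which takes N2 from the sulfonyl azide and passes its trifluoroacetyl group to the sulfonamide nitrogen, a sequence suited to aryl methyl ketones that resist direct diazo transfer.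

Step 5
Reactants: 8 1-[2-{[4-(benzyloxy)phenyl]methoxy}-4,5,6-trimethoxy-3-(3-methylbut-2-en-1-yl)phenyl]-2-diazoethan-1-one
Product: 9 (2S)-2-[4-(benzyloxy)phenyl]-5,6,7-trimethoxy-8-(3-methylbut-2-en-1-yl)-2,3-dihydro-4H-chromen-4-one
Conditions: Rh2(PTTL)4 (1–2 mol%, enantiomer giving (2S)-9), CH2Cl2 (high dilution), 4 Å MS, 0 °C to rt, slow addition of 8
Reagents that add atoms: none
Why: Rh2(PTTL)4 displaces N2 from 8 to give an electrophilic rhodium carbenoid at C3, which inserts into an O–CH2 C–H bond of the 4-benzyloxybenzyl ether through a concerted, asynchronous three-centre transition state with hydride-transfer character, so that C2–C3 and C3–H form together. It is the known intramolecular carbenoid C–H insertion of 2-alkoxyaryl α-diazoketones to chroman-4-ones under chiral dirhodium tetracarboxylates, applied here to a benzyl ether so that a flavanone results. Ring C closes as a six-membered ring by 1,6-insertion, because the atom that would lead to the usual five-membered ring is O1, which bears no hydrogen. C2 is the only new stereocentre and is controlled by the catalyst alone: the chiral pocket of the four N-phthaloyl-tert-leucinate ligands differentiates the enantiotopic hydrogens, and replacement of the pro-S hydrogen with retention gives 2S. The step needs insertion at this CH2 to outrun oxonium ylide formation at O1 or at the 5-OMe oxygen with Stevens [1,2]-shift to a benzofuranone, insertion into the 5-OCH3 group, and attack on the prenyl alkene or on ring B. The substrate secures this because the CH2 is activated twice (α to O1 and benzylic to an electron-rich ring) whereas a methoxy C–H is primary, both aryl ether oxygens are weak donors whose ylides form reversibly under rhodium carboxylates (copper is avoided), the C8 prenyl group sits meta to the carbenoid arm and cannot reach it, and slow addition at high dilution suppresses bimolecular cyclopropanation and carbene dimerisation.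

Step 6
Reactants: 9 (2S)-2-[4-(benzyloxy)phenyl]-5,6,7-trimethoxy-8-(3-methylbut-2-en-1-yl)-2,3-dihydro-4H-chromen-4-one
Product: 10 (2S)-5-hydroxy-2-(4-hydroxyphenyl)-6,7-dimethoxy-8-(3-methylbut-2-en-1-yl)-2,3-dihydro-4H-chromen-4-one
Conditions: BCl3, pentamethylbenzene, CH2Cl2, −78 to 0 °C; quench with pH 7 buffer
Reagents that add atoms: none
Why: Lewis-acid ether cleavage; BCl3 chelated between the C4 carbonyl and the peri 5-OMe oxygen cleaves only that methyl ether and also cleaves the 4'-benzyl ether with pentamethylbenzene trapping the benzyl cation, while the low temperature, the electron-poor O–BCl2 state of ring B and the neutral quench should keep the prenyl alkene, the 6- and 7-OMe groups and the C2 configuration intact.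

Compound list
1 | 1-(6-hydroxy-2,3,4-trimethoxyphenyl)ethan-1-one | CC(=O)c1c(O)cc(OC)c(OC)c1OC | starting material
2 | 1-(2-hydroxy-3-iodo-4,5,6-trimethoxyphenyl)ethan-1-one | CC(=O)c1c(O)c(I)c(OC)c(OC)c1OC | intermediate
3 | 4-(benzyloxy)benzyl chloride | ClCc1ccc(OCc2ccccc2)cc1 | starting material
4 | 1-(2-{[4-(benzyloxy)phenyl]methoxy}-3-iodo-4,5,6-trimethoxyphenyl)ethan-1-one | CC(=O)c1c(OCc2ccc(OCc3ccccc3)cc2)c(I)c(OC)c(OC)c1OC | intermediate
5 | tributyl(3-methylbut-2-en-1-yl)stannane | CCCC[Sn](CCCC)(CCCC)CC=C(C)C | starting material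
6 | 1-[2-{[4-(benzyloxy)phenyl]methoxy}-4,5,6-trimethoxy-3-(3-methylbut-2-en-1-yl)phenyl]ethan-1-one | CC(=O)c1c(OCc2ccc(OCc3ccccc3)cc2)c(CC=C(C)C)c(OC)c(OC)c1OC | intermediate
7 | 1-[2-{[4-(benzyloxy)phenyl]methoxy}-4,5,6-trimethoxy-3-(3-methylbut-2-en-1-yl)phenyl]-4,4,4-trifluorobutane-1,3-dione (not isolated) | O=C(CC(=O)C(F)(F)F)c1c(OCc2ccc(OCc3ccccc3)cc2)c(CC=C(C)C)c(OC)c(OC)c1OC | intermediate
8 | 1-[2-{[4-(benzyloxy)phenyl]methoxy}-4,5,6-trimethoxy-3-(3-methylbut-2-en-1-yl)phenyl]-2-diazoethan-1-one | [N-]=[N+]=CC(=O)c1c(OCc2ccc(OCc3ccccc3)cc2)c(CC=C(C)C)c(OC)c(OC)c1OC | intermediate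
9 | (2S)-2-[4-(benzyloxy)phenyl]-5,6,7-trimethoxy-8-(3-methylbut-2-en-1-yl)-2,3-dihydro-4H-chromen-4-one | COc1c(OC)c2c(c(CC=C(C)C)c1OC)O[C@H](c1ccc(OCc3ccccc3)cc1)CC2=O | intermediate
10 | (2S)-5-hydroxy-2-(4-hydroxyphenyl)-6,7-dimethoxy-8-(3-methylbut-2-en-1-yl)-2,3-dihydro-4H-chromen-4-one | COc1c(O)c2c(c(CC=C(C)C)c1OC)O[C@H](c1ccc(O)cc1)CC2=O | target

Total step count: 6. Longest linear sequence: 6 steps (1 to 10).

Steps most likely to fail

Step 5.
- **What may go wrong:** the carbenoid is diverted to an oxonium ylide at O1, followed by [1,2]-migration of the electron-rich benzyl group, or the two enantiotopic hydrogens are only weakly discriminated.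
- **Fallback idea (sets out from 2, returns at 9):** ring C is closed at the same C2–C3 bond, but as a C2=C3 double bond by intramolecular Wittig olefination of an aryl ester. The stereocentre is set afterwards by copper hydride.
- **Ester and ylide:** 2 is acylated with 4-(benzyloxy)benzoyl chloride (Et3N, DMAP, CH2Cl2) to 2-acetyl-6-iodo-3,4,5-trimethoxyphenyl 4-(benzyloxy)benzoate F1. CuBr2 in EtOAc/CHCl3 at reflux gives 2-(bromoacetyl)-6-iodo-3,4,5-trimethoxyphenyl 4-(benzyloxy)benzoate F2. PPh3 in toluene gives {2-[2-{[4-(benzyloxy)benzoyl]oxy}-3-iodo-4,5,6-trimethoxyphenyl]-2-oxoethyl}triphenylphosphonium bromide F3. Aqueous Na2CO3 liberates the acyl-stabilised ylide 2-iodo-3,4,5-trimethoxy-6-[(triphenylphosphoranylidene)acetyl]phenyl 4-(benzyloxy)benzoate F4.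
- **Ring closure and prenylation:** in refluxing toluene the ylide olefinates the neighbouring ester carbonyl to give 2-[4-(benzyloxy)phenyl]-8-iodo-5,6,7-trimethoxy-4H-chromen-4-one F5. Stille coupling with 5 gives 2-[4-(benzyloxy)phenyl]-5,6,7-trimethoxy-8-(3-methylbut-2-en-1-yl)-4H-chromen-4-one F6.
- **Stereocentre:** asymmetric conjugate reduction, known for chromones, uses Cu(OAc)2, the DTBM-SEGPHOS enantiomer that delivers hydride to the C2 face leading to 2S, and (EtO)2MeSiH with t-BuOH in toluene. It should leave the isolated prenyl alkene untouched and give 9.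

Step 6.
- **What may go wrong:** acid-induced hydrochlorination or cationic cyclisation of the prenyl chain, or further demethylation at C6, during the Lewis-acid unmasking.
- **Fallback idea (sets out from 4, returns at 10):** the order of events is changed so that the prenyl group never meets BCl3. The C8 iodide is carried through and the prenyl group is installed last.
- **Sequence:** 4 undergoes the same diazo transfer through 1-(2-{[4-(benzyloxy)phenyl]methoxy}-3-iodo-4,5,6-trimethoxyphenyl)-4,4,4-trifluorobutane-1,3-dione F7 to 1-(2-{[4-(benzyloxy)phenyl]methoxy}-3-iodo-4,5,6-trimethoxyphenyl)-2-diazoethan-1-one F8. The same rhodium-catalysed insertion gives (2S)-2-[4-(benzyloxy)phenyl]-8-iodo-5,6,7-trimethoxy-2,3-dihydro-4H-chromen-4-one F9. BCl3 with pentamethylbenzene gives (2S)-5-hydroxy-2-(4-hydroxyphenyl)-8-iodo-6,7-dimethoxy-2,3-dihydro-4H-chromen-4-one F10. A neutral Stille coupling with 5 (Pd(PPh3)4, DMF) delivers 10.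

Step 3.
- **What may go wrong:** sluggish coupling at an iodide flanked by two ortho oxygen substituents, protodeiodination, or allylic transposition to the 1,1-dimethylallyl isomer.
- **Fallback idea (sets out from 1, returns at 6):** the prenyl group is delivered by a sigmatropic route without any halide.
- **Sequence:** 1 is O-alkylated at the tertiary allyl terminus with tert-butyl 2-methylbut-3-en-2-yl carbonate and Pd(PPh3)4 (THF, 0 °C) to 1-{2,3,4-trimethoxy-6-[(2-methylbut-3-en-2-yl)oxy]phenyl}ethan-1-one F11. Aromatic Claisen rearrangement (toluene, 110 °C) moves the allyl unit with inversion to the only free ortho carbon and gives 1-[2-hydroxy-4,5,6-trimethoxy-3-(3-methylbut-2-en-1-yl)phenyl]ethan-1-one F12. Williamson alkylation with 3 (K2CO3, DMF) gives 6.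

Further compounds
F1 | step 5 | 2-acetyl-6-iodo-3,4,5-trimethoxyphenyl 4-(benzyloxy)benzoate | CC(=O)c1c(OC(=O)c2ccc(OCc3ccccc3)cc2)c(I)c(OC)c(OC)c1OC
F2 | step 5 | 2-(bromoacetyl)-6-iodo-3,4,5-trimethoxyphenyl 4-(benzyloxy)benzoate | O=C(CBr)c1c(OC(=O)c2ccc(OCc3ccccc3)cc2)c(I)c(OC)c(OC)c1OC
F3 | step 5 | {2-[2-{[4-(benzyloxy)benzoyl]oxy}-3-iodo-4,5,6-trimethoxyphenyl]-2-oxoethyl}triphenylphosphonium bromide | [Br-].O=C(C[P+](c1ccccc1)(c1ccccc1)c1ccccc1)c1c(OC(=O)c2ccc(OCc3ccccc3)cc2)c(I)c(OC)c(OC)c1OC
F4 | step 5 | 2-iodo-3,4,5-trimethoxy-6-[(triphenylphosphoranylidene)acetyl]phenyl 4-(benzyloxy)benzoate | O=C(C=P(c1ccccc1)(c1ccccc1)c1ccccc1)c1c(OC(=O)c2ccc(OCc3ccccc3)cc2)c(I)c(OC)c(OC)c1OC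
F5 | step 5 | 2-[4-(benzyloxy)phenyl]-8-iodo-5,6,7-trimethoxy-4H-chromen-4-one | COc1c(OC)c2c(c(I)c1OC)OC(=CC2=O)c1ccc(OCc3ccccc3)cc1
F6 | step 5 | 2-[4-(benzyloxy)phenyl]-5,6,7-trimethoxy-8-(3-methylbut-2-en-1-yl)-4H-chromen-4-one | COc1c(OC)c2c(c(CC=C(C)C)c1OC)OC(=CC2=O)c1ccc(OCc3ccccc3)cc1
F7 | step 6 | 1-(2-{[4-(benzyloxy)phenyl]methoxy}-3-iodo-4,5,6-trimethoxyphenyl)-4,4,4-trifluorobutane-1,3-dione | O=C(CC(=O)C(F)(F)F)c1c(OCc2ccc(OCc3ccccc3)cc2)c(I)c(OC)c(OC)c1OC
F8 | step 6 | 1-(2-{[4-(benzyloxy)phenyl]methoxy}-3-iodo-4,5,6-trimethoxyphenyl)-2-diazoethan-1-one | [N-]=[N+]=CC(=O)c1c(OCc2ccc(OCc3ccccc3)cc2)c(I)c(OC)c(OC)c1OC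
F9 | step 6 | (2S)-2-[4-(benzyloxy)phenyl]-8-iodo-5,6,7-trimethoxy-2,3-dihydro-4H-chromen-4-one | COc1c(OC)c2c(c(I)c1OC)O[C@H](c1ccc(OCc3ccccc3)cc1)CC2=O
F10 | step 6 | (2S)-5-hydroxy-2-(4-hydroxyphenyl)-8-iodo-6,7-dimethoxy-2,3-dihydro-4H-chromen-4-one | COc1c(O)c2c(c(I)c1OC)O[C@H](c1ccc(O)cc1)CC2=O
F11 | step 3 | 1-{2,3,4-trimethoxy-6-[(2-methylbut-3-en-2-yl)oxy]phenyl}ethan-1-one | CC(=O)c1c(OC(C)(C)C=C)cc(OC)c(OC)c1OC
F12 | step 3 | 1-[2-hydroxy-4,5,6-trimethoxy-3-(3-methylbut-2-en-1-yl)phenyl]ethan-1-one | CC(=O)c1c(O)c(CC=C(C)C)c(OC)c(OC)c1OC
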